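**Retrosynthetic overview**

1. Feature (target ring numbering: C1 butanoyl, C2/C4/C6 OH, C3 CH3, C5 bridge): the bridge CH2 together with C5 of ring A and C5' of ring B is a three-carbon unit flanked on both sides by oxygen-bearing carbons. It maps onto the three methylene carbons of a glutaryl unit, so the ring bonds C4–C5 and C4'–C5' join a glutaryl α-carbon to a former ester carbonyl.
2. Disconnection 1: both aryl–C(=O) bonds at C1/C1' (double Friedel–Crafts C-butanoylation of the single free carbon of each ring) lead back to bis(2,4,6-trihydroxy-3-methylphenyl)methane and two molecules of butanoic acid.
3. Disconnection 2 (key): ring bonds C4–C5 and C4'–C5' (double intramolecular Claisen condensation) lead back to acyclic dimethyl 2,12-dimethyl-3,5,9,11-tetraoxotridecanedioate.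
4. Disconnection 3: chain bonds C4–C5 and C9–C10 of that diester (γ-acylation of a β-keto ester dianion) lead back to dimethyl glutarate and two molecules of methyl 2-methyl-3-oxobutanoate.
5. Ring order: no ring exists before step 2; rings A and B are then closed in one operation, one after the other, and are only substituted in step 3.

Key step: step 2

Remark: the target is achiral, so no stereocenter has to be set. The open-chain tetraoxo diester is carried as its mixture of epimers at the two methine carbons and of keto–enol tautomers. Its chain numbering (C1 and C13 ester carbons, C6 and C8 glutaryl α-carbons, C7 future bridge) is used in step 2.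

**Route**

Step 1
Reactants: 1 dimethyl glutarate; 2 methyl 2-methyl-3-oxobutanoate (two molecules are incorporated per molecule of 1)
Product: 4 dimethyl 2,12-dimethyl-3,5,9,11-tetraoxotridecanedioate, via sodium lithium dianion of methyl 2-methyl-3-oxobutanoate 3 (not isolated)
Conditions: 2 (4.4 equiv), NaH (4.6 equiv), THF, 0 °C; n-BuLi (4.4 equiv), 0 °C; then 1 (1.0 equiv), −78 to 0 °C; cold dilute aq HCl; crude 4 used promptly
Reagents that add atoms: methyl 2-methyl-3-oxobutanoate (the second molecule of 2, which acylates the second ester group of 1 as its dianion 3), CC(=O)C(C)C(=O)OC
Why: γ-Acylation of a β-keto ester dianion by an ester (crossed Claisen condensation): the terminal CH2 carbanion of 3 is far more nucleophilic than its internal stabilized enolate and attacks each of the two ester carbonyls of 1, while the further equivalent of 3 per ester group deprotonates the new 1,3-diketone and so protects it from further addition and from Dieckmann closure onto the remaining ester.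

Step 2
Reactants: 4 dimethyl 2,12-dimethyl-3,5,9,11-tetraoxotridecanedioate
Product: 6 bis(2,4,6-trihydroxy-3-methylphenyl)methane, via methyl 2-methyl-3,5-dioxo-7-(2,4,6-trihydroxy-3-methylphenyl)heptanoate 5 (not isolated)
Conditions: 4 added to NaOMe (12 equiv) in dry, degassed MeOH, 0 °C; then sealed vessel, 120–150 °C, Ar; cold aq HCl
Reagents that add atoms: none
Why: Excess methoxide converts both 3,5-dicarbonyl units into their enolates at once, and reversible proton transfer through the solvent then provides a small stationary amount of the carbanion at the glutaryl α-carbon (C6, later C8), which adds to the neighbouring ester carbonyl (C1, later C13); loss of methoxide gives a cyclohexane-1,3,5-trione whose tautomerization to the phloroglucinolate is not reversed and so pulls every preceding equilibrium forward. The closest known reaction type is the intramolecular Claisen (Dieckmann-type) condensation by which δ-keto esters give cyclohexane-1,3-diones and 3,5-dioxoalkanoates give phloroglucinols, and the same deprotonation at the far α-carbon of a diketone enolate under alkoxide operates in the double oxalylation of acetone. Ring A closes in 6-exo-trig mode through the C6–C1 bond and ring B in the same mode through the C8–C13 bond, by way of the monocyclic keto ester 5. No stereocenter is formed, and the labile centers C2 and C12 end as the methyl-bearing aromatic carbons. The step needs Claisen closure onto the ester to win over aldol closure of C4 onto C9 (or C10 onto C5) across the 1,5-diketone; full deprotonation of both diketone units, secured by adding 4 to the base and never the reverse, buries C5 and C9 inside enolates so that the ester is the only acceptor, and the methyl group on C2 lowers the acidity there so that the ester stays largely un-enolized. Any 4-hydroxy-2-pyrone formed by O-acylation is opened again by methoxide at the lactone carbonyl and returns to the open chain.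

Step 3
Reactants: 6 bis(2,4,6-trihydroxy-3-methylphenyl)methane; 7 butanoic acid (two molecules are incorporated, one per ring)
Product: 8 methylene-bis-methylphlorobutyrophenone (the target)
Conditions: 7 (6 equiv, also the reaction medium), BF3·OEt2 (8 equiv), 60–80 °C, Ar; then ice-water
Reagents that add atoms: butanoic acid (the second molecule of 7, which acylates the second ring), CCCC(=O)O
Why: Twofold Friedel–Crafts C-acylation of a phloroglucinol by a carboxylic acid activated with BF3, one butanoyl group per ring: each ring of 6 has exactly one unsubstituted carbon, flanked by two hydroxyl groups, so only one regioisomer can form, any O-butanoate rearranges to the ketone under BF3 (Fries-type equilibration), and after acylation no ring carbon is left free for further C-acylation.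

**Compound list**

1 | dimethyl glutarate (dimethyl pentanedioate) | COC(=O)CCCC(=O)OC | starting material
2 | methyl 2-methyl-3-oxobutanoate (racemic) | CC(=O)C(C)C(=O)OC | starting material
3 | sodium lithium dianion of methyl 2-methyl-3-oxobutanoate (deprotonated at C2 and at the terminal C4) | [Na+].[Li+].[CH2-]C(=O)[C-](C)C(=O)OC | intermediate
4 | dimethyl 2,12-dimethyl-3,5,9,11-tetraoxotridecanedioate (mixture of C2/C12 epimers and keto–enol tautomers) | COC(=O)C(C)C(=O)CC(=O)CCCC(=O)CC(=O)C(C)C(=O)OC | intermediate
5 | methyl 2-methyl-3,5-dioxo-7-(2,4,6-trihydroxy-3-methylphenyl)heptanoate (C2 epimer mixture) | COC(=O)C(C)C(=O)CC(=O)CCc1c(O)cc(O)c(C)c1O | intermediate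
6 | bis(2,4,6-trihydroxy-3-methylphenyl)methane | Cc1c(O)cc(O)c(Cc2c(O)cc(O)c(C)c2O)c1O | intermediate
7 | butanoic acid | CCCC(=O)O | starting material
8 | methylene-bis-methylphlorobutyrophenone, 1,1'-[methylenebis(2,4,6-trihydroxy-5-methyl-3,1-phenylene)]bis(butan-1-one) | CCCC(=O)c1c(O)c(C)c(O)c(Cc2c(O)c(C)c(O)c(C(=O)CCC)c2O)c1O | target

**Step count and risks**

Total step count: 3. Longest linear sequence: 3 steps (1 or 2 → 4 → 6 → 8).

Steps most likely to fail:

1. Step 2 (key step). What may go wrong: the closure is slow because the reacting carbanion at C6/C8 is only a minor tautomer of the diketone enolate. At the temperature needed, the chain can be lost by methanolysis (retro-Claisen cleavage) of the diketone units or by demethylation of the ester by methoxide. Aldol closure across the 1,5-diketone can intervene wherever deprotonation is incomplete, and the second ring may fail to close. Fallback, setting out from 4: the acidity pattern is changed by masking the C3/C11 carbonyls as methyl enol ethers. Compound 4 is lactonized with DBU (2.5 equiv) in toluene at reflux to 6,6'-(propane-1,3-diyl)bis(4-hydroxy-3-methyl-2H-pyran-2-one) F1. This is O-methylated at both 4-hydroxyl groups with Me2SO4 and K2CO3 in acetone at reflux to 6,6'-(propane-1,3-diyl)bis(4-methoxy-3-methyl-2H-pyran-2-one) F2. Heating F2 with NaOMe in MeOH in a sealed vessel (about 180 °C) opens each lactone to a methyl 3-methoxy-5-oxoalk-2-enoate. There C2 is an sp2 carbon that can no longer enolize the ester, and the acidity gap between C4 and C6 is much smaller, so the ketone α-carbon should close on the ester to give bis(2,6-dihydroxy-4-methoxy-3-methylphenyl)methane F3. Cleavage of the two aryl methyl ethers with BBr3 in CH2Cl2 (−78 °C to room temperature) comes back to the route at 6.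

2. Step 3. What may go wrong: acid-induced scrambling or loss of the methylene bridge (ipso-protonation at the bridge-bearing ring carbon and departure of a hydroxybenzyl cation) under warm BF3, and incomplete acylation of the second ring. Fallback, setting out from 6: the electrophile is changed from an acylium-type species to a nitrilium species at low temperature (Houben–Hoesch reaction). Compound 6 is treated with butanenitrile (two molecules are taken up, one per ring), ZnCl2 and dry HCl in Et2O at 0 °C to precipitate 1,1'-[methylenebis(2,4,6-trihydroxy-5-methyl-3,1-phenylene)]bis(butan-1-iminium) dichloride F4. Hydrolysis of F4 in warm water comes back to the route at 8.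

3. Step 1. What may go wrong: quenching of the dianion by proton transfer from the product before the second ester has reacted, Dieckmann closure of the mono-acylated intermediate onto the remaining ester, and aldol or lactone formation while 4 is handled. Fallback, setting out from 1: the diester is converted with MeNH(OMe)·HCl and i-PrMgCl (THF, −20 °C) into N1,N5-dimethoxy-N1,N5-dimethylpentanediamide F5. Reaction of F5 with dianion 3 (2.4 equiv, THF, −78 to 0 °C) should stop at the chelated tetrahedral adducts, which neither consume further dianion nor cyclize. Cold acidic work-up comes back to the route at 4.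

**Further compounds**

F1 | step 2 | 6,6'-(propane-1,3-diyl)bis(4-hydroxy-3-methyl-2H-pyran-2-one) | CC1=C(O)C=C(CCCC2=CC(O)=C(C)C(=O)O2)OC1=O
F2 | step 2 | 6,6'-(propane-1,3-diyl)bis(4-methoxy-3-methyl-2H-pyran-2-one) | COC1=C(C)C(=O)OC(CCCC2=CC(OC)=C(C)C(=O)O2)=C1
F3 | step 2 | bis(2,6-dihydroxy-4-methoxy-3-methylphenyl)methane | COc1cc(O)c(Cc2c(O)cc(OC)c(C)c2O)c(O)c1C
F4 | step 3 | 1,1'-[methylenebis(2,4,6-trihydroxy-5-methyl-3,1-phenylene)]bis(butan-1-iminium) dichloride | CCCC(=[NH2+])c1c(O)c(C)c(O)c(Cc2c(O)c(C)c(O)c(C(=[NH2+])CCC)c2O)c1O.[Cl-].[Cl-]
F5 | step 1 | N1,N5-dimethoxy-N1,N5-dimethylpentanediamide | CON(C)C(=O)CCCC(=O)N(C)OC
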